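## The problem

Target 17 is a single cyclohexene ring in which every sp3 carbon bears oxygen: benzoates at C1 and C4 on either side of the C2=C3 double bond, a secondary hydroxyl at C5, and at C6 a tertiary hydroxyl together with the hydroxymethyl carbon C7 (C1 is the benzoate carbon next to the quaternary C6). The four contiguous stereocenters are C1 (S), C4 (R), C5 (S) and C6 (S): the two benzoates are cis to each other and to C7, and the cis C5/C6 diol lies on the other face. Taken alone, the C1(O)–C2=C3–C4(O) half is a meso fragment, so the question of absolute configuration is the question of telling C1 from C4. Two oxygens already standing on one face at C1 and C4 can send a suprafacial addition across C5=C6 to the other face, so C1 and C4 can control C5 and C6 together, whereas the reverse order offers no such leverage. The benzoates sit next to free hydroxyls (acyl shifts under base), are allylic, and do not survive hydride reduction of C7; on the way, every 3,6-dioxygenated cyclohexadiene and every β-oxygenated carbonyl intermediate is one elimination away from a benzene ring. The enabling feature is that C1(O)–C2=C3–C4(O) with cis oxygens is the skeleton of cis-cyclopent-4-ene-1,3-diol; if its fifth ring carbon is a ketone (the future C5), the missing C6 with C7 is what a diazoacetate carbon inserts into one of two enantiotopic C–C(=O) bonds.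

## Retrosynthesis

**17 ⇒ 16 ⇒ 15 ⇒ 14 (benzoates last but one).** The acyl C–O bonds at O1 and O4 are cut, but the final forward operation must be non-basic, so 17 is released from the fully protected dibenzoate 16 by acid. 16 comes from diol 15 and 15 from the bis-silyl ether 14. Benzoates cannot be carried earlier: they would be reduced with C7 and would be leaving groups in every enolate step, whereas silyl ethers are inert and bulky. The forward steps ask only for acylation of two secondary allylic alcohols with nothing else free, and for an acid hydrolysis that does not move acyl groups.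

**14 ⇒ 13 ⇒ 12 (masking the triol).** The ketal C–O bonds at O5/O6 and the O7–CPh3 bond are cut. A direct acetonide on triol 12 could close on O5/O6 or on O6/O7. Tritylation of the primary hydroxyl first (13) leaves one diol and one possible dioxolane (14). Both groups leave together under acid at the end.

**12 ⇒ 10 (both C–O bonds at C5 and C6).** Cutting the two C–O bonds together leads to dienol 10 and asks for one syn-dihydroxylation anti to both silyloxy groups, which sets C5 and C6 at once. Two neighbouring cuts were weighed and set aside.
- Keeping the ketone oxygen of 7 at C5 and hydroxylating the enol at C6 would be shorter. The hydride that must then reduce C5 would approach from the face of the new C6 hydroxyl, away from the C4 silyloxy group and the C6 ester, and give the C5 epimer.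
- Dihydroxylating ester 9 directly fails on chemoselectivity. C2=C3 and C5=C6 are flanked by the same two silyloxy carbons and differ only in that C5=C6 is trisubstituted and conjugated to the ester, so an electrophilic osmium reagent would take C2=C3.

Reducing the ester first turns the handicap into a handle: the allylic hydroxyl of 10 can steer a hydrogen-bond-accepting osmium reagent to its own double bond.

**10 ⇒ 9 ⇒ 8 ⇒ 7 (C7 oxidation level and the C5 hydrogen).** The C7–H bonds (ester reduction), the C5–H bond (from C5–OTf) and the O–S bond of enol triflate 8 are cut, which leads back to β-keto ester 7. The C5 ketone oxygen is removed on purpose so that both diol oxygens can return together from one face. The forward steps must form and reduce the enol triflate without the enolate expelling the β-silyloxy group.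

**7 ⇒ 5 + 6 (key disconnection).** C5–C6 and C6–C1 are cut and the original C5–C1 bond is restored, a retro ring expansion to meso ketone 5 and ethyl diazoacetate 6. This beats any cut that builds the ring by cyclisation: C1, C4 and the double bond arrive already correct, the precursor has a mirror plane and seven carbons fewer in stereochemical bookkeeping, and one catalyst-controlled event fixes the absolute configuration. The forward reaction must make one of two enantiotopic ring bonds migrate.

**5 ⇒ 4 ⇒ 3 ⇒ 1 (the meso ring).** The C=O of 5 is traced to the exocyclic C=C of 4 (oxidative cleavage), the Si–O bonds are cut (diol 3), and both C–O bonds of 3 are cut to 6,6-dimethylfulvene 1 (addition of singlet oxygen across the ring diene, then O–O reduction). The fulvene is the stable form of a cyclopentadiene already functionalised at its fifth carbon.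

## Roads not taken

Alternative 1: Ireland–Claisen rearrangement of a manno-configured lactone.
- **Cut and key step.** The cut is C6–C1. The silyl ketene acetal of lactone A2, a six-membered lactone carrying an (E)-2-(4-methoxybenzyloxy)vinyl group on the carbon next to the ring oxygen, would rearrange: C6–C1 forms, the lactone C3–O bond breaks, C2=C3 appears and the carbocyclic acid A1 results.
- **Merits.** O4, O5 and O6 map onto O4, O3 and O2 of D-mannose A3, so absolute configuration comes from the chiral pool. The rearrangement is stereospecific, creates the quaternary C6 and C1 together, and A1 holds all four stereocenters with C7 at the acid level.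
- **Weak points.** The two-atom tether forces a boat, so the C1 configuration hinges on a geometrically pure (E)-enol ether built on a sugar aldehyde. The lactone enolate has a β-oxygen (O5) that can be expelled. Reaching A2 from A3 needs chain extension, oxidation at the anomeric carbon and three differentiated protecting groups. After A1 the acid must still be reduced and the benzyl-type ethers exchanged for benzoates.
- **Comparison.** This road is better in certainty of absolute configuration and rests on a known reaction class, whereas step 4 of the chosen plan is without precedent. The chosen plan sets against it a three-step access to 5 from a hydrocarbon, no alkene-geometry issue, and a fallback in known chemistry.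

Alternative 2: Para-quinol desymmetrised by an acetal oxa-Michael cascade.
- **Cut and key step.** The cut is the C5–O bond; no skeletal bond is formed. The tertiary hydroxyl of para-quinol A5 forms a hemiacetal with an aliphatic aldehyde, and its oxygen adds to one of the two enantiotopic enone β-carbons under a chiral Brønsted acid to give dioxolane A4. C5–O is set cis to O6 by the tether and the absolute configuration by the catalyst.
- **Merits.** The reaction class is known for para-quinols, all seven carbons are present from the start, A5 is a few steps from a phenol, and the acetal doubles as diol protection.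
- **Weak points.** A4 holds only two of the four stereocenters. Its ketone sits at C3, C4 is a methylene and C1 an alkene carbon. C4 must be oxygenated trans to O5, and the enone must be epoxidised and transposed (Wharton) to bring O1 and C2=C3 into place. Each step needs facial control next to the quaternary C6, where neither face is clearly favoured and O1 must enter syn to the silyloxymethyl arm.
- **Comparison.** This road is better in the precedent of its key step and in brevity up to it. The chosen plan sets against it that C1, C4 and the double bond come correct from the meso ring, leaving one syn-dihydroxylation controlled by both existing oxygens.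

Alternative 3: Endo Diels–Alder reaction.
- **Cut and key step.** C4–C5 and C6–C1 are cut. Diene A7 and dioxole ester A8 would combine in an endo-ester [4+2] cycloaddition to give A6.
- **Merits.** The ring and all four stereocenters (relative) arise in one convergent step, with C7 as an ester and the diol already an acetonide. On paper it is the shortest road.
- **Weak points.** A7 is a weakly activated diene and A8 a push–pull, trisubstituted alkene, so the partners are electronically mismatched and need heat, under which A7 and A6 can lose acetic acid toward arenes. The preference of the ester over the dioxole ring for the endo position is not assured. A6 would be racemic, with no reliable handle for a chiral Lewis acid on a hindered tert-butyl ester. The acetates would not survive reduction of the ester, so an acyl exchange with C7 protection is still needed.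
- **Comparison.** If the cycloaddition worked, this road would be shorter and more convergent than the chosen plan. The chosen plan sets against it a defined source of absolute configuration, a ring-forming step at low temperature on an activated ketone, and C1/C4 stereocenters that do not depend on endo/exo selectivity.

Key step: step 4

Assumption: the sense of induction of the scandium catalyst on a meso α,α′-dioxygenated cyclopentenone cannot be read from the known cyclohexanone cases. The route is written for ligand L*, the twofold-symmetric N,N′-dioxide of 1,1′-(propane-1,3-diyl)bis[N-(2,6-diisopropylphenyl)piperidine-2-carboxamide]; it is used as the enantiomer that delivers the drawn configuration of 7.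

Remark: 7 is written as its keto tautomer; the ester-bearing carbon is labile and is flattened in step 5.

## Route

Step 1
Reactants: 1 6,6-dimethylfulvene
Product: 3 (1R,3S)-2-(propan-2-ylidene)cyclopent-4-ene-1,3-diol (meso; hydroxyls cis), via bicyclic endoperoxide 2 (not isolated)
Conditions: O2, hν (visible), methylene blue (cat.), thiourea, MeOH, −30 → 0 °C
Reagents that add atoms: dioxygen, O=O
Why: Singlet oxygen adds across the ring diene in a [4+2] cycloaddition, placing both C–O bonds on one face (the cis relation of the future C1 and C4); thiourea in the flask reduces the O–O bond of 2 at low temperature before the endoperoxide can rearrange.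

Step 2
Reactants: 3 (1R,3S)-2-(propan-2-ylidene)cyclopent-4-ene-1,3-diol
Product: 4 meso cis-3,5-bis(tert-butyldimethylsilyloxy)-4-(propan-2-ylidene)cyclopent-1-ene
Conditions: TBSCl, imidazole, DMF, rt
Reagents that add atoms: tert-butyldimethylsilyl chloride, C[Si](C)(Cl)C(C)(C)C
Why: Standard silylation of secondary allylic alcohols under basic conditions, which avoids ionisation of the doubly allylic carbinols; the bulky, non-coordinating silyl ethers later shield one ring face.

Step 3
Reactants: 4 meso cis-3,5-bis(tert-butyldimethylsilyloxy)-4-(propan-2-ylidene)cyclopent-1-ene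
Product: 5 (2R,5S)-2,5-bis(tert-butyldimethylsilyloxy)cyclopent-3-en-1-one (meso; silyloxy groups cis)
Conditions: O3, CH2Cl2–MeOH, −78 °C (Sudan Red 7B end point); then Me2S, −78 °C → rt
Reagents that add atoms: ozone, [O-][O+]=O
Why: Ozonolysis with reductive work-up; the tetrasubstituted exocyclic alkene is the more electron-rich double bond and should be consumed first when ozone is dosed to the indicator end point. Ketone 5 is kept away from base because its α-hydrogens are activated and epimerisation or conjugation would destroy the meso ring.

Step 4
Reactants: 5 (2R,5S)-2,5-bis(tert-butyldimethylsilyloxy)cyclopent-3-en-1-one; 6 ethyl diazoacetate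
Product: 7 ethyl (1R,2S,5R)-2,5-bis(tert-butyldimethylsilyloxy)-6-oxocyclohex-3-ene-1-carboxylate (silyloxy groups cis; ester carbon epimerisable)
Conditions: Sc(OTf)3 (10 mol%), L* (12 mol%) as the single enantiomer that gives 7, 4 Å molecular sieves, CH2Cl2, −20 °C
Reagents that add atoms: none
Why: Proposed new method: the scandium-bound ketone of 5 is attacked by the diazo carbon of 6 from the face opposite the two silyloxy groups (C5–C6 forms), and in the β-oxido diazonium adduct the ring bond antiperiplanar to the leaving N2 shifts from the carbinol carbon C5 to C6 (C6–C1 forms, C5–C1 breaks) as the C5 carbonyl is restored; the closest known reaction type is the Sc(OTf)3/chiral N,N′-dioxide catalysed desymmetrizing ring expansion of 4-substituted cyclohexanones with α-diazo esters, an enantioselective form of the Lewis acid promoted diazoacetate homologation of cyclic ketones. The cyclohexene ring is thus made by a one-carbon 1,2-shift ring expansion of the cyclopentene ring (Tiffeneau–Demjanov type) and not by a cyclisation. The migrating carbon keeps its configuration, so C1 and C4 are the untouched carbinol carbons of the meso ketone and stay cis. The two C–C(=O) bonds are enantiotopic, and the one selectivity the step needs is which of them migrates; the twofold-symmetric ligand sphere on trivalent scandium fixes the enantioface of the diazo ester and the rotamer of the adduct, and this decides which carbinol becomes C1 and hence the absolute configuration of 7. The new center at C6 arises with inversion at the diazo carbon but lies between two carbonyls and is erased in step 5. Both candidate migrating carbons are secondary, allylic and oxygen-bearing, which should favour the shift over closure of the adduct to a glycidic ester, and the two α-oxygens activate the ketone toward addition. Low temperature and the absence of base are required because 5 can slip into conjugation and 7 can lose silanol toward an arene.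

Step 5
Reactants: 7 ethyl (1R,2S,5R)-2,5-bis(tert-butyldimethylsilyloxy)-6-oxocyclohex-3-ene-1-carboxylate
Product: 8 ethyl (3R,6S)-3,6-bis(tert-butyldimethylsilyloxy)-2-[(trifluoromethanesulfonyl)oxy]cyclohexa-1,4-diene-1-carboxylate
Conditions: Tf2O, i-Pr2NEt, CH2Cl2, −78 °C
Reagents that add atoms: trifluoromethanesulfonic anhydride, O=S(=O)(OS(=O)(=O)C(F)(F)F)C(F)(F)F
Why: The β-keto ester enolises only between its two carbonyls, and O-sulfonylation of that enol gives the vinyl triflate; low temperature and a hindered amine keep the enolate short-lived so that it does not expel the β-silyloxy group, and the C4 center α to the ketone is not touched.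

Step 6
Reactants: 8 ethyl (3R,6S)-3,6-bis(tert-butyldimethylsilyloxy)-2-[(trifluoromethanesulfonyl)oxy]cyclohexa-1,4-diene-1-carboxylate
Product: 9 ethyl (3R,6S)-3,6-bis(tert-butyldimethylsilyloxy)cyclohexa-1,4-diene-1-carboxylate
Conditions: Pd(OAc)2 (5 mol%), PPh3 (10 mol%), HCO2H, Et3N, DMF, 50 °C
Reagents that add atoms: none
Why: Formate reduction of a vinyl triflate: zerovalent palladium formed in the flask inserts into the C–OTf bond, formate replaces triflate and loses CO2 to give a palladium hydride, and reductive elimination forms the C5–H bond. β-Triflyloxy enoates are among the best substrates, and allylic silyl ethers are not ionised by the catalyst.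

Step 7
Reactants: 9 ethyl (3R,6S)-3,6-bis(tert-butyldimethylsilyloxy)cyclohexa-1,4-diene-1-carboxylate
Product: 10 [(3R,6S)-3,6-bis(tert-butyldimethylsilyloxy)cyclohexa-1,4-dien-1-yl]methanol
Conditions: i-Bu2AlH, CH2Cl2, −78 °C; aq. potassium sodium tartrate
Reagents that add atoms: none
Why: 1,2-Reduction of the conjugated ester by the aluminium hydride at low temperature; the silyl ethers and both alkenes are untouched.

Step 8
Reactants: 10 [(3R,6S)-3,6-bis(tert-butyldimethylsilyloxy)cyclohexa-1,4-dien-1-yl]methanol
Product: 12 (1S,2S,3R,6S)-3,6-bis(tert-butyldimethylsilyloxy)-1-(hydroxymethyl)cyclohex-4-ene-1,2-diol, via TMEDA-bound cyclic osmate ester 11 (not isolated)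
Conditions: OsO4 (1.05 equiv), TMEDA (1.1 equiv), CH2Cl2, −78 °C; then aq. Na2SO3, THF, reflux
Reagents that add atoms: osmium tetroxide, O=[Os](=O)(=O)=O
Why: Hydrogen-bond-directed dihydroxylation: the OsO4·TMEDA complex accepts a hydrogen bond from the allylic hydroxyl and so adds to C5=C6 in preference to C2=C3. The [3+2] addition is suprafacial and takes the face opposite both silyloxy groups, which sets C5 and C6 together (both oxygens trans to O1 and O4); reductive hydrolysis of the hexavalent osmium ester 11 frees the triol.

Step 9
Reactants: 12 (1S,2S,3R,6S)-3,6-bis(tert-butyldimethylsilyloxy)-1-(hydroxymethyl)cyclohex-4-ene-1,2-diol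
Product: 13 (1S,2S,3R,6S)-3,6-bis(tert-butyldimethylsilyloxy)-1-[(triphenylmethoxy)methyl]cyclohex-4-ene-1,2-diol
Conditions: TrCl, Et3N, DMAP (cat.), CH2Cl2, rt
Reagents that add atoms: triphenylmethyl chloride, ClC(c1ccccc1)(c1ccccc1)c1ccccc1
Why: Tritylation is selective for the primary hydroxyl on steric grounds; the secondary C5 and tertiary C6 hydroxyls remain.

Step 10
Reactants: 13 (1S,2S,3R,6S)-3,6-bis(tert-butyldimethylsilyloxy)-1-[(triphenylmethoxy)methyl]cyclohex-4-ene-1,2-diol
Product: 14 (3aS,4R,7S,7aS)-4,7-bis(tert-butyldimethylsilyloxy)-2,2-dimethyl-7a-[(triphenylmethoxy)methyl]-3a,4,7,7a-tetrahydro-1,3-benzodioxole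
Conditions: 2-methoxypropene, PPTS (cat.), CH2Cl2, 0 °C → rt
Reagents that add atoms: 2-methoxypropene, COC(C)=C
Why: Acid-catalysed ketalisation closes a cis-fused dioxolane on the only remaining diol; trityl and silyl ethers tolerate pyridinium tosylate in an aprotic solvent.

Step 11
Reactants: 14 (3aS,4R,7S,7aS)-4,7-bis(tert-butyldimethylsilyloxy)-2,2-dimethyl-7a-[(triphenylmethoxy)methyl]-3a,4,7,7a-tetrahydro-1,3-benzodioxole
Product: 15 (3aS,4R,7S,7aR)-2,2-dimethyl-7a-[(triphenylmethoxy)methyl]-3a,4,7,7a-tetrahydro-1,3-benzodioxole-4,7-diol
Conditions: Bu4NF, THF, 0 °C → rt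
Reagents that add atoms: none
Why: Fluoride cleaves both Si–O bonds; the acetonide and trityl ether are inert, and no ester is present that could migrate under the basic conditions.

Step 12
Reactants: 15 (3aS,4R,7S,7aR)-2,2-dimethyl-7a-[(triphenylmethoxy)methyl]-3a,4,7,7a-tetrahydro-1,3-benzodioxole-4,7-diol
Product: 16 (3aS,4R,7S,7aR)-2,2-dimethyl-7a-[(triphenylmethoxy)methyl]-3a,4,7,7a-tetrahydro-1,3-benzodioxole-4,7-diyl dibenzoate
Conditions: BzCl, pyridine, DMAP (cat.), CH2Cl2, 0 °C → rt
Reagents that add atoms: benzoyl chloride, O=C(Cl)c1ccccc1
Why: Acyl transfer with nucleophilic catalysis to the two secondary allylic alcohols, the only free hydroxyls; the configuration at C1 and C4 is retained because the C–O bonds are not touched.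

Step 13
Reactants: 16 (3aS,4R,7S,7aR)-2,2-dimethyl-7a-[(triphenylmethoxy)methyl]-3a,4,7,7a-tetrahydro-1,3-benzodioxole-4,7-diyl dibenzoate
Product: 17 (1R,4S,5S,6S)-5,6-dihydroxy-5-(hydroxymethyl)cyclohex-2-ene-1,4-diyl dibenzoate (the target; C1 S, C4 R, C5 S, C6 S in the numbering used here)
Conditions: CF3CO2H–H2O (9:1), CH2Cl2, 0 °C
Reagents that add atoms: none
Why: Aqueous acid hydrolyses the ketal and ionises the trityl ether. Under acid the benzoates do not migrate to the neighbouring hydroxyls, and the allylic C–O bonds are not ionised because the adjacent carbons carry oxygen.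

## Compound list

1 | 6,6-dimethylfulvene | CC(C)=C1C=CC=C1 | starting material
2 | 7-(propan-2-ylidene)-2,3-dioxabicyclo[2.2.1]hept-5-ene (meso endoperoxide) | CC(C)=C1[C@@H](O2)C=C[C@H]1O2 | intermediate
3 | (1R,3S)-2-(propan-2-ylidene)cyclopent-4-ene-1,3-diol (meso, cis) | CC(C)=C1[C@@H](O)C=C[C@H]1O | intermediate
4 | meso cis-3,5-bis(tert-butyldimethylsilyloxy)-4-(propan-2-ylidene)cyclopent-1-ene | CC(C)=C1[C@@H](O[Si](C)(C)C(C)(C)C)C=C[C@H]1O[Si](C)(C)C(C)(C)C | intermediate
5 | (2R,5S)-2,5-bis(tert-butyldimethylsilyloxy)cyclopent-3-en-1-one (meso, cis) | O=C1[C@@H](O[Si](C)(C)C(C)(C)C)C=C[C@H]1O[Si](C)(C)C(C)(C)C | intermediate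
6 | ethyl diazoacetate | CCOC(=O)C=[N+]=[N-] | starting material
7 | ethyl (1R,2S,5R)-2,5-bis(tert-butyldimethylsilyloxy)-6-oxocyclohex-3-ene-1-carboxylate (keto form, ester carbon labile) | CCOC(=O)[C@@H]1[C@@H](O[Si](C)(C)C(C)(C)C)C=C[C@@H](O[Si](C)(C)C(C)(C)C)C1=O | intermediate
8 | ethyl (3R,6S)-3,6-bis(tert-butyldimethylsilyloxy)-2-[(trifluoromethanesulfonyl)oxy]cyclohexa-1,4-diene-1-carboxylate | CCOC(=O)C1=C(OS(=O)(=O)C(F)(F)F)[C@H](O[Si](C)(C)C(C)(C)C)C=C[C@@H]1O[Si](C)(C)C(C)(C)C | intermediate
9 | ethyl (3R,6S)-3,6-bis(tert-butyldimethylsilyloxy)cyclohexa-1,4-diene-1-carboxylate | CCOC(=O)C1=C[C@H](O[Si](C)(C)C(C)(C)C)C=C[C@@H]1O[Si](C)(C)C(C)(C)C | intermediate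
10 | [(3R,6S)-3,6-bis(tert-butyldimethylsilyloxy)cyclohexa-1,4-dien-1-yl]methanol | OCC1=C[C@H](O[Si](C)(C)C(C)(C)C)C=C[C@@H]1O[Si](C)(C)C(C)(C)C | intermediate
11 | cyclic dioxo-osmium ester of the C5/C6 diol of 12 with bound TMEDA (hexavalent osmium) | CC(C)(C)[Si](C)(C)O[C@H]1C=C[C@@H](O[Si](C)(C)C(C)(C)C)[C@H](O2)[C@@]1(O[Os]2(=O)=O)CO.CN(C)CCN(C)C | intermediate
12 | (1S,2S,3R,6S)-3,6-bis(tert-butyldimethylsilyloxy)-1-(hydroxymethyl)cyclohex-4-ene-1,2-diol | CC(C)(C)[Si](C)(C)O[C@H]1C=C[C@@H](O[Si](C)(C)C(C)(C)C)[C@H](O)[C@@]1(O)CO | intermediate
13 | (1S,2S,3R,6S)-3,6-bis(tert-butyldimethylsilyloxy)-1-[(triphenylmethoxy)methyl]cyclohex-4-ene-1,2-diol | CC(C)(C)[Si](C)(C)O[C@H]1C=C[C@@H](O[Si](C)(C)C(C)(C)C)[C@H](O)[C@@]1(O)COC(c1ccccc1)(c1ccccc1)c1ccccc1 | intermediate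
14 | (3aS,4R,7S,7aS)-4,7-bis(tert-butyldimethylsilyloxy)-2,2-dimethyl-7a-[(triphenylmethoxy)methyl]-3a,4,7,7a-tetrahydro-1,3-benzodioxole | CC(C)(C)[Si](C)(C)O[C@H]1C=C[C@@H](O[Si](C)(C)C(C)(C)C)[C@H](OC(C)(C)O2)[C@@]12COC(c1ccccc1)(c1ccccc1)c1ccccc1 | intermediate
15 | (3aS,4R,7S,7aR)-2,2-dimethyl-7a-[(triphenylmethoxy)methyl]-3a,4,7,7a-tetrahydro-1,3-benzodioxole-4,7-diol | O[C@H]1C=C[C@@H](O)[C@H](OC(C)(C)O2)[C@@]12COC(c1ccccc1)(c1ccccc1)c1ccccc1 | intermediate
16 | (3aS,4R,7S,7aR)-2,2-dimethyl-7a-[(triphenylmethoxy)methyl]-3a,4,7,7a-tetrahydro-1,3-benzodioxole-4,7-diyl dibenzoate | O=C(O[C@H]1C=C[C@@H](OC(=O)c2ccccc2)[C@H](OC(C)(C)O3)[C@@]13COC(c1ccccc1)(c1ccccc1)c1ccccc1)c1ccccc1 | intermediate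
17 | (1R,4S,5S,6S)-5,6-dihydroxy-5-(hydroxymethyl)cyclohex-2-ene-1,4-diyl dibenzoate | O=C(O[C@H]1C=C[C@@H](OC(=O)c2ccccc2)[C@H](O)[C@@]1(O)CO)c1ccccc1 | target

## Step count and weak points

Total: 13 steps. Longest linear sequence: 13 steps, from 1 to 17; 6 enters at step 4.

**Step 4 (key step, new method).**
- What may go wrong: poor discrimination between the two enantiotopic C–C(=O) bonds, since the stereocenters sit directly on the migrating carbons; closure of the diazonium adduct to a glycidic ester in place of the shift; Lewis acid induced drift of the β,γ-unsaturated ketone into conjugation; sequestration of scandium by the chelating β-keto ester product.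
- Fallback in known chemistry, from 5: the ring expansion is run with the achiral promoter BF3·OEt2 (CH2Cl2, −78 °C) and (1R,2S,5R)-menthyl diazoacetate F1 in place of 6. The auxiliary is too remote to choose the migrating bond, so the menthyl keto ester of the wanted ring series F2 forms together with its ring-antipodal diastereomer F3. Triflation of the mixture as in step 5 gives the menthyl enol triflate F4 and its diastereomer F5, which have no labile center and are separated by chromatography or crystallisation. F4 is reduced as in step 6 to the menthyl dienoate F6, and i-Bu2AlH reduction of F6 as in step 7 releases menthol and rejoins the route at 10. About half of the material is given up.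

**Step 3.**
- What may go wrong: over-oxidation through attack of ozone on the ring alkene, and base- or acid-induced epimerisation or conjugation of 5 during work-up.
- Fallback, from 4: mCPBA (NaHCO3, CH2Cl2, 0 °C) epoxidises the tetrasubstituted alkene, far more nucleophilic toward a peracid than the ring alkene, to the spiro-epoxide F7. H5IO6 in wet ether then opens and cleaves the epoxide to acetone and 5, where the route is rejoined.

**Step 5.**
- What may go wrong: loss of silanol from the enolate by E1cB elimination, followed by aromatisation to a salicylate.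
- Fallback, from 7: Zn(BH4)2 (Et2O, 0 °C) reduces the ketone under neutral conditions to the β-hydroxy ester F8. MsCl/Et3N converts it to the mesylate F9, and DBU eliminates methanesulfonate through the transient ester enolate, mesylate being far the better leaving group, to give 9.

**Step 8.**
- What may go wrong: poor chemoselectivity between C5=C6 and C2=C3, double dihydroxylation, or sluggish cleavage of the osmate ester.
- Fallback, from 9: KMnO4 under cold buffered conditions (acetone–H2O, MgSO4, −20 °C) adds fastest to electron-poor conjugated alkenes, the opposite preference to OsO4. It should dihydroxylate the enoate from the face anti to the silyloxy groups to give diol ester F10. LiBH4 (THF, 0 °C) reduces the α-hydroxy ester and rejoins the route at 12.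

## Further compounds

F1 | step 4 | (1R,2S,5R)-menthyl diazoacetate | [N-]=[N+]=CC(=O)O[C@@H]1C[C@H](C)CC[C@H]1C(C)C
F2 | step 4 | (1R,2S,5R)-menthyl (1R,2S,5R)-2,5-bis(tert-butyldimethylsilyloxy)-6-oxocyclohex-3-ene-1-carboxylate (wanted ring series) | O=C(O[C@@H]1C[C@H](C)CC[C@H]1C(C)C)[C@@H]1[C@@H](O[Si](C)(C)C(C)(C)C)C=C[C@@H](O[Si](C)(C)C(C)(C)C)C1=O
F3 | step 4 | (1R,2S,5R)-menthyl (1S,2R,5S)-2,5-bis(tert-butyldimethylsilyloxy)-6-oxocyclohex-3-ene-1-carboxylate (ring-antipodal diastereomer) | O=C(O[C@@H]1C[C@H](C)CC[C@H]1C(C)C)[C@H]1[C@H](O[Si](C)(C)C(C)(C)C)C=C[C@H](O[Si](C)(C)C(C)(C)C)C1=O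
F4 | step 4 | (1R,2S,5R)-menthyl (3R,6S)-3,6-bis(tert-butyldimethylsilyloxy)-2-[(trifluoromethanesulfonyl)oxy]cyclohexa-1,4-diene-1-carboxylate | O=C(O[C@@H]1C[C@H](C)CC[C@H]1C(C)C)C1=C(OS(=O)(=O)C(F)(F)F)[C@H](O[Si](C)(C)C(C)(C)C)C=C[C@@H]1O[Si](C)(C)C(C)(C)C
F5 | step 4 | (1R,2S,5R)-menthyl (3S,6R)-3,6-bis(tert-butyldimethylsilyloxy)-2-[(trifluoromethanesulfonyl)oxy]cyclohexa-1,4-diene-1-carboxylate (unwanted diastereomer) | O=C(O[C@@H]1C[C@H](C)CC[C@H]1C(C)C)C1=C(OS(=O)(=O)C(F)(F)F)[C@@H](O[Si](C)(C)C(C)(C)C)C=C[C@H]1O[Si](C)(C)C(C)(C)C
F6 | step 4 | (1R,2S,5R)-menthyl (3R,6S)-3,6-bis(tert-butyldimethylsilyloxy)cyclohexa-1,4-diene-1-carboxylate | O=C(O[C@@H]1C[C@H](C)CC[C@H]1C(C)C)C1=C[C@H](O[Si](C)(C)C(C)(C)C)C=C[C@@H]1O[Si](C)(C)C(C)(C)C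
F7 | step 3 | meso 4,7-bis(tert-butyldimethylsilyloxy)-2,2-dimethyl-1-oxaspiro[2.4]hept-5-ene (epoxide oxygen anti to the silyloxy groups) | CC1(C)O[C@@]12[C@@H](O[Si](C)(C)C(C)(C)C)C=C[C@H]2O[Si](C)(C)C(C)(C)C
F8 | step 5 | ethyl (2S,5R)-2,5-bis(tert-butyldimethylsilyloxy)-6-hydroxycyclohex-3-ene-1-carboxylate (carbinol and ester centers as formed, both removed on elimination) | CCOC(=O)C1[C@@H](O[Si](C)(C)C(C)(C)C)C=C[C@@H](O[Si](C)(C)C(C)(C)C)C1O
F9 | step 5 | ethyl (2S,5R)-2,5-bis(tert-butyldimethylsilyloxy)-6-(methanesulfonyloxy)cyclohex-3-ene-1-carboxylate | CCOC(=O)C1[C@@H](O[Si](C)(C)C(C)(C)C)C=C[C@@H](O[Si](C)(C)C(C)(C)C)C1OS(C)(=O)=O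
F10 | step 8 | ethyl (1S,2S,3R,6S)-3,6-bis(tert-butyldimethylsilyloxy)-1,2-dihydroxycyclohex-4-ene-1-carboxylate | CC(C)(C)[Si](C)(C)O[C@H]1C=C[C@@H](O[Si](C)(C)C(C)(C)C)[C@H](O)[C@@]1(O)C(=O)OCC
A1 | alternative 1 | cis-fused acetonide of 1,4-bis(4-methoxybenzyloxy)-5,6-dihydroxycyclohex-2-ene-6-carboxylic acid (target numbering) | COc1ccc(CO[C@H]2C=C[C@@H](OCc3ccc(OC)cc3)[C@@H]3OC(C)(C)O[C@]23C(=O)O)cc1
A2 | alternative 1 | (E)-6-deoxy-2,3-O-isopropylidene-4,7-di-O-(4-methoxybenzyl)-D-manno-hept-6-enono-1,5-lactone | COc1ccc(CO/C=C/[C@H]2OC(=O)[C@@H](OC(C)(C)O3)[C@@H]3[C@@H]2OCc2ccc(OC)cc2)cc1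
A3 | alternative 1 | D-mannose (pyranose form) | OC[C@H]1OC(O)[C@@H](O)[C@@H](O)[C@@H]1O
A4 | alternative 2 | cis-fused 2-methyl-7a-[(tert-butyldimethylsilyloxy)methyl]-3a,7a-dihydro-1,3-benzodioxol-5(4H)-one | O=C1C=C[C@@]2(CO[Si](C)(C)C(C)(C)C)O[C@H](C)O[C@H]2C1
A5 | alternative 2 | 4-hydroxy-4-[(tert-butyldimethylsilyloxy)methyl]cyclohexa-2,5-dien-1-one | O=C1C=CC(O)(CO[Si](C)(C)C(C)(C)C)C=C1
A6 | alternative 3 | tert-butyl 4,7-diacetoxy-2,2-dimethyl-3a,4,7,7a-tetrahydro-1,3-benzodioxole-3a-carboxylate (endo-ester adduct) | CC(=O)O[C@H]1C=C[C@@H](OC(C)=O)[C@@H]2OC(C)(C)O[C@]12C(=O)OC(C)(C)C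
A7 | alternative 3 | (1E,3E)-buta-1,3-diene-1,4-diyl diacetate | CC(=O)O/C=C/C=C/OC(C)=O
A8 | alternative 3 | tert-butyl 2,2-dimethyl-1,3-dioxole-4-carboxylate | CC1(C)OC=C(O1)C(=O)OC(C)(C)C
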